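**Retrosynthetic overview**
1. Ring A of the target 14 is disconnected last: a decarboxylative [4+2] benzannulation (the proposed new step) of aryl hex-2-ynoate 4 with 3-methoxyglutaconic anhydride 11 forms two ring C–C bonds and extrudes CO2.
2. The depside C(acyl)–O(aryl) bond is made first, while the acyl partner is still an unhindered alkynoic acid: Steglich esterification of atraric acid 1 (ring B, purchased intact) with hex-2-ynoic acid 2.
3. Anhydride 11 comes from dimethyl 3-oxopentanedioate 5 by enol-ether formation, saponification and cyclodehydration.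
4. Ring order: ring B (bought), then the pyrandione ring of 11, then ring A, which is formed directly with its final OH/OMe/propyl pattern.

Assumption: the target SMILES has no stereocentre or other stereogenic element, so the "single enantiomer" is the achiral compound itself and no stereocontrol is needed.

**Step 1**
Reactants: 1 methyl 2,4-dihydroxy-3,6-dimethylbenzoate (atraric acid); 2 hex-2-ynoic acid
Product: 4 methyl 4-(hex-2-ynoyloxy)-2-hydroxy-3,6-dimethylbenzoate, via O-acylisourea 3 (not isolated)
Conditions: 2 (1.05 equiv), DCC (1.1 equiv), DMAP (5 mol%), CH2Cl2, 0 °C → rt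
Reagents that add atoms: none
Why: Steglich esterification with an unhindered alk-2-ynoic acid; only the 4-OH of 1 reacts because the 2-OH is hydrogen-bonded to the ester carbonyl and flanked by CH3 and CO2Me, and no stereocentre is formed.

**Step 2**
Reactants: 5 dimethyl 3-oxopentanedioate
Product: 7 dimethyl (2E)-3-methoxypent-2-enedioate, via dimethyl ketal 6 (not isolated)
Conditions: HC(OMe)3 (3 equiv), TsOH·H2O (2 mol%), neat, 60 °C, then distil
Reagents that add atoms: trimethyl orthoformate COC(OC)OC
Why: Acid-catalysed ketalisation by the orthoformate followed by loss of methanol from ketal 6 (enol-ether formation of a β-keto ester) gives the conjugated β-methoxy enoate as the thermodynamically preferred E isomer; no stereocentre is formed.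

**Step 3**
Reactants: 7 dimethyl (2E)-3-methoxypent-2-enedioate
Product: 9 (2E)-3-methoxypent-2-enedioic acid, via disodium dicarboxylate 8 (not isolated)
Conditions: NaOH (2.5 equiv), H2O/MeOH 1:1, 0 °C → rt; then 2 M HCl to pH 2 at 0 °C, EtOAc extraction
Reagents that add atoms: sodium hydroxide [Na+].[OH-]
Why: Saponification (BAc2) of both methyl esters; the vinylogous-carbonate enol ether is stable to base and to brief cold acidification, and double-bond geometry is not critical because glutaconic acids equilibrate by 1,3-prototropy.

**Step 4**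
Reactants: 9 (2E)-3-methoxypent-2-enedioic acid
Product: 11 4-methoxy-2H-pyran-2,6(3H)-dione (3-methoxyglutaconic anhydride), via mixed acetic anhydride 10 (not isolated)
Conditions: Ac2O (1.2 equiv), EtOAc, 0 → 20 °C; evaporate, triturate with Et2O
Reagents that add atoms: none
Why: Cyclodehydration of a 1,5-diacid to the six-membered cyclic anhydride through mixed anhydride 10, the standard preparation of glutaconic-type anhydrides; the E acid carries the two carboxyl arms cis on the double bond, as ring closure requires.

**Step 5**
Reactants: 4 methyl 4-(hex-2-ynoyloxy)-2-hydroxy-3,6-dimethylbenzoate; 11 4-methoxy-2H-pyran-2,6(3H)-dione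
Product: 14 peruvinide A (methyl 2-hydroxy-4-[(2-hydroxy-4-methoxy-6-propylbenzoyl)oxy]-3,6-dimethylbenzoate), via hydroxypyranone tautomer 12 (not isolated), via bridged lactone cycloadduct 13 (not isolated)
Conditions: 11 (1.5 equiv), i-Pr2NEt (20 mol%), 4 Å MS, PhMe, 80 → 110 °C; 1 M HCl wash
Reagents that add atoms: none
Why: Proposed new method: a decarboxylative (Tamura-type) [4+2] benzannulation in which the enol form of the anhydride (hydroxypyranone 12, or its ammonium pyranolate under the amine catalyst) serves as an s-cis-locked, electron-rich 1,3-dioxygenated diene; its nucleophilic C3 bonds to the electrophilic β-carbon of the aryl ynoate and its oxygenated C6 bonds to the α-carbon, and irreversible retro-Diels–Alder loss of CO2 from lactone 13 gives the 2-hydroxy-4-methoxy-6-propylbenzoate ring with regiochemistry fixed by diene/dienophile polarity (the anhydride anion is symmetric, so only one regioisomer is possible) and with no stereocentre surviving; the closest known reaction types are the Tamura cycloaddition of homophthalic anhydrides with quinones or acetylenedicarboxylates and the Diels–Alder/CO2-extrusion of 2-pyranones with alkynes, and the new element is the pairing of a 3-alkoxyglutaconic anhydride with a non-activated β-alkyl aryl alkynoate to build a depside ring on a preformed aryl ester in the presence of a free phenol.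

**Compound list**
1 | methyl 2,4-dihydroxy-3,6-dimethylbenzoate (atraric acid) | COC(=O)c1c(C)cc(O)c(C)c1O | starting material
2 | hex-2-ynoic acid | CCCC#CC(=O)O | starting material
3 | N,N'-dicyclohexyl-O-(hex-2-ynoyl)isourea | CCCC#CC(=O)OC(=NC1CCCCC1)NC1CCCCC1 | intermediate
4 | methyl 4-(hex-2-ynoyloxy)-2-hydroxy-3,6-dimethylbenzoate | CCCC#CC(=O)Oc1cc(C)c(C(=O)OC)c(O)c1C | intermediate
5 | dimethyl 3-oxopentanedioate | COC(=O)CC(=O)CC(=O)OC | starting material
6 | dimethyl 3,3-dimethoxypentanedioate | COC(=O)CC(OC)(OC)CC(=O)OC | intermediate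
7 | dimethyl (2E)-3-methoxypent-2-enedioate | COC(=O)/C=C(/OC)CC(=O)OC | intermediate
8 | disodium (2E)-3-methoxypent-2-enedioate | [Na+].[Na+].[O-]C(=O)/C=C(/OC)CC([O-])=O | intermediate
9 | (2E)-3-methoxypent-2-enedioic acid | OC(=O)/C=C(/OC)CC(=O)O | intermediate
10 | acetic (3E)-4-carboxy-3-methoxybut-3-enoic anhydride | CC(=O)OC(=O)C/C(OC)=C\C(=O)O | intermediate
11 | 4-methoxy-2H-pyran-2,6(3H)-dione (3-methoxyglutaconic anhydride) | COC1=CC(=O)OC(=O)C1 | intermediate
12 | 6-hydroxy-4-methoxy-2H-pyran-2-one (enol tautomer of 11) | COc1cc(O)oc(=O)c1 | intermediate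
13 | 3-hydroxy-4-(methoxycarbonyl)-2,5-dimethylphenyl 1-hydroxy-8-methoxy-3-oxo-5-propyl-2-oxabicyclo[2.2.2]octa-5,7-diene-6-carboxylate (racemic) | CCCC1=C(C(=O)Oc2cc(C)c(C(=O)OC)c(O)c2C)C2(O)OC(=O)C1C(OC)=C2 | intermediate
14 | peruvinide A, methyl 2-hydroxy-4-[(2-hydroxy-4-methoxy-6-propylbenzoyl)oxy]-3,6-dimethylbenzoate | CCCc1cc(OC)cc(O)c1C(=O)Oc1cc(C)c(C(=O)OC)c(O)c1C | target

**Totals**
Total step count: 5. Longest linear sequence: 4 steps (steps 2, 3, 4, 5; compound 5 to 14), with step 1 as a one-step convergent branch.

**Three steps most likely to fail**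

Step 5 (the proposed new benzannulation). The β-alkyl ynoate may be too weak a dienophile, the pyranolate may instead attack the aryl ester carbonyl, or the anhydride may self-condense. The fallback is the classical depside esterification, which is known chemistry and a different disconnection; it sets out from compound 1 and comes back to the route at compound 14. Commercial methyl 2,4-dihydroxy-6-propylbenzoate is methylated at its non-chelated 4-OH (MeI, K2CO3, acetone, reflux) to methyl 2-hydroxy-4-methoxy-6-propylbenzoate F1. This is saponified (KOH, DMSO/H2O, 90 °C; cold dilute HCl) to 2-hydroxy-4-methoxy-6-propylbenzoic acid F2. F2 and 1 are then condensed with TFAA in toluene at rt, the acid reacting as 2-hydroxy-4-methoxy-6-propylbenzoic trifluoroacetic anhydride F3 with the free 4-OH of 1 to give 14.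

Step 4 (anhydride formation). Anhydride 11 is an acidic, enolisable, moisture-sensitive compound that may O-acetylate or decompose on isolation. The fallback drops the anhydride and uses an open-chain diene; it sets out from compound 4 and comes back to the route at compound 14. Commercial methyl (E)-3-methoxybut-2-enoate is converted (LDA, TMSCl, THF, −78 °C) into (1E)-1,3-dimethoxy-1-(trimethylsilyloxy)buta-1,3-diene F4 (Brassard's diene). A thermal Diels–Alder reaction with 4 (3 equiv diene, PhMe, 110 °C) gives 3-hydroxy-4-(methoxycarbonyl)-2,5-dimethylphenyl 4,6-dimethoxy-2-propyl-6-(trimethylsilyloxy)cyclohexa-1,4-diene-1-carboxylate F5. F5 aromatises by loss of methanol to methyl 2-hydroxy-4-{[4-methoxy-2-propyl-6-(trimethylsilyloxy)benzoyl]oxy}-3,6-dimethylbenzoate F6, and dilute HCl in MeOH then releases 14.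

Step 3 (saponification). On acidification the enol ether may hydrolyse or the β,γ-unsaturated acid may decarboxylate, and the diacid is water-soluble. The fallback avoids water and the free diacid; it sets out from compound 7 and comes back to the route at compound 11. Diester 7 is cleaved under anhydrous conditions with KOSiMe3 (2.2 equiv, THF, rt) to dipotassium (2E)-3-methoxypent-2-enedioate F7, which is filtered, dried and ring-closed directly with TFAA (1.05 equiv, CH2Cl2, 0 °C) to anhydride 11.

**Further compounds**
F1 | step 5 | methyl 2-hydroxy-4-methoxy-6-propylbenzoate | CCCc1cc(OC)cc(O)c1C(=O)OC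
F2 | step 5 | 2-hydroxy-4-methoxy-6-propylbenzoic acid | CCCc1cc(OC)cc(O)c1C(=O)O
F3 | step 5 | 2-hydroxy-4-methoxy-6-propylbenzoic trifluoroacetic anhydride | CCCc1cc(OC)cc(O)c1C(=O)OC(=O)C(F)(F)F
F4 | step 4 | (1E)-1,3-dimethoxy-1-(trimethylsilyloxy)buta-1,3-diene | C=C(OC)/C=C(\OC)O[Si](C)(C)C
F5 | step 4 | 3-hydroxy-4-(methoxycarbonyl)-2,5-dimethylphenyl 4,6-dimethoxy-2-propyl-6-(trimethylsilyloxy)cyclohexa-1,4-diene-1-carboxylate (racemic) | CCCC1=C(C(=O)Oc2cc(C)c(C(=O)OC)c(O)c2C)C(OC)(O[Si](C)(C)C)C=C(OC)C1
F6 | step 4 | methyl 2-hydroxy-4-{[4-methoxy-2-propyl-6-(trimethylsilyloxy)benzoyl]oxy}-3,6-dimethylbenzoate | CCCc1cc(OC)cc(O[Si](C)(C)C)c1C(=O)Oc1cc(C)c(C(=O)OC)c(O)c1C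
F7 | step 3 | dipotassium (2E)-3-methoxypent-2-enedioate | [K+].[K+].[O-]C(=O)/C=C(/OC)CC([O-])=O
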